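Both chroman rings are cut at once across O1–C2 and C3–C4. In each flavan unit C4 and O1 sit on neighbouring carbons of the benzo ring (C4a and C8a), which is a masked ortho-quinone methide, while C2–C3 with its phenyl group is simply styrene. One chiral-acid-catalysed double hetero-Diels–Alder reaction with two molecules of styrene should therefore build both dihydropyran rings, four bonds and both C2 stereocentres (S,S). The precursor is the methylene-bridged diarylmethane that carries, on each ring, a free phenol next to a CH2OH group, a methoxy group on the other side of it and a benzyl ether para to it. It is assembled by directed lithiation, ionic reduction and double formylation.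

Key step: step 8

Assumption: CIP analysis of the target gives S at C2 of both flavan units. TRIP, which is 3,3'-bis(2,4,6-triisopropylphenyl)-1,1'-binaphthyl-2,2'-diyl hydrogen phosphate, is used as the enantiomer that delivers this configuration; the sense of induction is to be established on the first run. Ring A is the benzo ring of the flavan joined through C8, ring B that of the flavan joined through C6, and C2–C8a are flavan locants.

Step 1
Reactants: 1 5-methoxyresorcinol
Product: 2 1-methoxy-3,5-bis(methoxymethoxy)benzene
Conditions: MOMCl (2.4 equiv), i-Pr2NEt, CH2Cl2, 0 °C to rt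
Reagents that add atoms: chloromethyl methyl ether (MOMCl), COCCl
Why: Williamson-type O-alkylation of both phenols with the α-chloro ether should give the bis-acetal, whose two MOM groups later direct lithiation to the carbon between them.

Step 2
Reactants: 3 2,4-dihydroxy-6-methoxybenzaldehyde
Product: 5 2-methoxy-4,6-bis(methoxymethoxy)benzaldehyde, via disodium bis-phenoxide 4 (not isolated)
Conditions: NaH (2.4 equiv), DMF, 0 °C; then MOMCl (2.4 equiv), 0 °C to rt
Reagents that add atoms: chloromethyl methyl ether (MOMCl), COCCl
Why: Williamson etherification in which NaH deprotonates both phenols, the hydrogen-bonded 2-OH included, so that no acidic proton is left to quench the aryllithium of step 3.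

Step 3
Reactants: 2 1-methoxy-3,5-bis(methoxymethoxy)benzene; 5 2-methoxy-4,6-bis(methoxymethoxy)benzaldehyde
Product: 7 [2-methoxy-4,6-bis(methoxymethoxy)phenyl][4-methoxy-2,6-bis(methoxymethoxy)phenyl]methanol (racemic), via aryllithium 6 (not isolated)
Conditions: 2, n-BuLi, THF, 0 °C, 1 h; then 5, −78 °C to 0 °C; then H2O
Reagents that add atoms: none
Why: Directed ortho-metalation, in which the two MOM ethers cooperatively direct n-BuLi to the carbon between them (methoxy is the weaker director), followed by 1,2-addition to the non-enolisable aldehyde; this fixes the bridge carbon between the two oxygens of ring A and between OMe and O of ring B, and the racemic carbinol centre is removed in step 4.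

Step 4
Reactants: 7 [2-methoxy-4,6-bis(methoxymethoxy)phenyl][4-methoxy-2,6-bis(methoxymethoxy)phenyl]methanol
Product: 9 2-[(2,4-dihydroxy-6-methoxyphenyl)methyl]-5-methoxybenzene-1,3-diol, via tetrakis-MOM diarylmethane 8 (not isolated)
Conditions: Et3SiH (3 equiv), TFA, CH2Cl2, −20 °C to 0 °C; then HCl, MeOH, 40 °C
Reagents that add atoms: none
Why: Ionic hydrogenation (Kursanov–Parnes), in which TFA ionises the doubly benzylic carbinol to a bis(trialkoxyphenyl)methyl cation that Et3SiH reduces to the CH2 bridge; acid-catalysed acetal exchange in methanol then removes all four MOM groups as dimethoxymethane, methanol trapping the methoxymethyl cation before it can alkylate the electron-rich rings.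

Step 5
Reactants: 9 2-[(2,4-dihydroxy-6-methoxyphenyl)methyl]-5-methoxybenzene-1,3-diol
Product: 11 3-[(3-formyl-4,6-dihydroxy-2-methoxyphenyl)methyl]-2,4-dihydroxy-6-methoxybenzaldehyde, via bis-iminium dichloride 10 (not isolated)
Conditions: POCl3 (2.4 equiv), DMF (Vilsmeier reagent preformed at 0 °C), MeCN, 0 °C to rt; then H2O, 50 °C
Reagents that add atoms: N,N-dimethylformamide, CN(C)C=O; water, O
Why: Vilsmeier–Haack formylation, an electrophilic aromatic substitution that on resorcinols goes para to a free hydroxyl; ring A offers two equivalent such positions, in ring B only the carbon between OH and OMe is para to a hydroxyl (the carbon between the two hydroxyls is not), and each ring is deactivated after one formylation.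

Step 6
Reactants: 11 3-[(3-formyl-4,6-dihydroxy-2-methoxyphenyl)methyl]-2,4-dihydroxy-6-methoxybenzaldehyde
Product: 12 4-(benzyloxy)-3-{[6-(benzyloxy)-3-formyl-4-hydroxy-2-methoxyphenyl]methyl}-2-hydroxy-6-methoxybenzaldehyde
Conditions: BnBr (2.1 equiv), K2CO3, DMF, rt
Reagents that add atoms: benzyl bromide, BrCc1ccccc1
Why: Selective Williamson O-benzylation, because the hydroxyl para to each formyl group is the more acidic and is not held in the hydrogen bond to the carbonyl; two equivalents of BnBr with mild base should alkylate only these two positions, the future C7 oxygens.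

Step 7
Reactants: 12 4-(benzyloxy)-3-{[6-(benzyloxy)-3-formyl-4-hydroxy-2-methoxyphenyl]methyl}-2-hydroxy-6-methoxybenzaldehyde
Product: 13 3-(benzyloxy)-2-{[6-(benzyloxy)-4-hydroxy-3-(hydroxymethyl)-2-methoxyphenyl]methyl}-6-(hydroxymethyl)-5-methoxyphenol
Conditions: NaBH4, THF/MeOH, −10 °C; pH 7 buffer work-up; used crude
Reagents that add atoms: none
Why: Borohydride reduction of both aldehydes to primary benzylic alcohols; low temperature, a short reaction time and a neutral work-up limit over-reduction through phenoxide-derived quinone methides and acid-triggered self-condensation of this labile diol.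

Step 8
Reactants: 13 3-(benzyloxy)-2-{[6-(benzyloxy)-4-hydroxy-3-(hydroxymethyl)-2-methoxyphenyl]methyl}-6-(hydroxymethyl)-5-methoxyphenol; 14 styrene (two molecules are incorporated, one at each site)
Product: 16 (2S)-7-(benzyloxy)-8-{[(2S)-7-(benzyloxy)-5-methoxy-2-phenyl-3,4-dihydro-2H-chromen-6-yl]methyl}-5-methoxy-2-phenyl-3,4-dihydro-2H-chromene, via bis(ortho-quinone methide) 15 (not isolated)
Conditions: TRIP (10 mol %; the antipode that gives (S,S)-16), styrene (20 equiv, of which 2 equiv are consumed), 5 Å MS, PhCF3, 0 °C to rt, 13 added slowly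
Reagents that add atoms: styrene (second molecule of 14), C=Cc1ccccc1
Why: Proposed new method: the chiral phosphoric acid protonates each benzylic hydroxyl, water leaves, and the resulting ortho-quinone methide (C4=C4a–C8a=O), hydrogen-bonded or ion-paired to the chiral phosphate, takes up one molecule of styrene with its CH2 terminus at C4 and its benzylic carbon at the carbonyl oxygen, which rearomatises the ring; the two sites are far apart and should react independently, so each molecule of 13 consumes two molecules of styrene and loses two of water, and 15 is only the formal doubly dehydrated form. The closest known chemistry is the thermal or acid-promoted racemic hetero-Diels–Alder reaction of ortho-quinone methides with styrenes to give flavans, together with chiral-phosphoric-acid-catalysed cycloadditions of ortho-quinone methides from ortho-hydroxybenzyl alcohols with more activated alkenes. Each dihydropyran ring is closed by an intermolecular inverse-electron-demand [4+2] cycloaddition, asynchronous and in the stepwise limit a C3–C4 bond formation followed by six-membered ring closure of the phenolic oxygen onto the benzylic cation. Each C2 stereocentre is set by the catalyst alone, whose 3,3'-aryl pocket around the phosphate-bound oxygen decides which face of the styrene benzylic carbon bonds to O1, and the antipode of the acid is chosen so that both centres come out S. The step needs regioselectivity (2-phenyl, not 3-phenyl), secured by the polarity of styrene, and chemoselectivity for styrene over the electron-rich arene CH positions and over para-quinone methide formation, secured by the large excess of styrene, the slow addition of 13 and the benzyl ethers on the C7 oxygens.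

Step 9
Reactants: 16 (2S)-7-(benzyloxy)-8-{[(2S)-7-(benzyloxy)-5-methoxy-2-phenyl-3,4-dihydro-2H-chromen-6-yl]methyl}-5-methoxy-2-phenyl-3,4-dihydro-2H-chromene
Product: 17 (2S)-8-{[(2S)-7-hydroxy-5-methoxy-2-phenyl-3,4-dihydro-2H-chromen-6-yl]methyl}-5-methoxy-2-phenyl-3,4-dihydro-2H-chromen-7-ol
Conditions: H2 (1 atm), Pd(OH)2/C, EtOAc/MeOH, rt
Reagents that add atoms: none
Why: Catalytic hydrogenolysis of the two aryl benzyl ethers, which under neutral conditions at 1 atm should be cleaved much faster than the cyclic benzylic C2–O1 bond of a flavan, and which leaves the C2 stereocentres untouched.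

Compound list
1 | 5-methoxyresorcinol (5-methoxybenzene-1,3-diol) | COc1cc(O)cc(O)c1 | starting material
2 | 1-methoxy-3,5-bis(methoxymethoxy)benzene | COCOc1cc(OC)cc(OCOC)c1 | intermediate
3 | 2,4-dihydroxy-6-methoxybenzaldehyde | COc1cc(O)cc(O)c1C=O | starting material
4 | disodium 4-formyl-5-methoxybenzene-1,3-bis(olate) | COc1cc([O-])cc([O-])c1C=O.[Na+].[Na+] | intermediate (not isolated)
5 | 2-methoxy-4,6-bis(methoxymethoxy)benzaldehyde | COCOc1cc(OC)c(C=O)c(OCOC)c1 | intermediate
6 | [4-methoxy-2,6-bis(methoxymethoxy)phenyl]lithium | [Li]c1c(OCOC)cc(OC)cc1OCOC | intermediate (not isolated)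
7 | [2-methoxy-4,6-bis(methoxymethoxy)phenyl][4-methoxy-2,6-bis(methoxymethoxy)phenyl]methanol (racemic) | OC(c1c(OCOC)cc(OC)cc1OCOC)c1c(OC)cc(OCOC)cc1OCOC | intermediate
8 | 1-methoxy-2-{[4-methoxy-2,6-bis(methoxymethoxy)phenyl]methyl}-3,5-bis(methoxymethoxy)benzene | COCOc1cc(OC)cc(OCOC)c1Cc1c(OC)cc(OCOC)cc1OCOC | intermediate (not isolated)
9 | 2-[(2,4-dihydroxy-6-methoxyphenyl)methyl]-5-methoxybenzene-1,3-diol | COc1cc(O)c(Cc2c(OC)cc(O)cc2O)c(O)c1 | intermediate
10 | bis(N,N-dimethyliminium) dichloride corresponding to dialdehyde 11 | COc1cc(O)c(Cc2c(O)cc(O)c(C=[N+](C)C)c2OC)c(O)c1C=[N+](C)C.[Cl-].[Cl-] | intermediate (not isolated)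
11 | 3-[(3-formyl-4,6-dihydroxy-2-methoxyphenyl)methyl]-2,4-dihydroxy-6-methoxybenzaldehyde | COc1cc(O)c(Cc2c(O)cc(O)c(C=O)c2OC)c(O)c1C=O | intermediate
12 | 4-(benzyloxy)-3-{[6-(benzyloxy)-3-formyl-4-hydroxy-2-methoxyphenyl]methyl}-2-hydroxy-6-methoxybenzaldehyde | COc1cc(OCc2ccccc2)c(Cc2c(OCc3ccccc3)cc(O)c(C=O)c2OC)c(O)c1C=O | intermediate
13 | 3-(benzyloxy)-2-{[6-(benzyloxy)-4-hydroxy-3-(hydroxymethyl)-2-methoxyphenyl]methyl}-6-(hydroxymethyl)-5-methoxyphenol | COc1cc(OCc2ccccc2)c(Cc2c(OCc3ccccc3)cc(O)c(CO)c2OC)c(O)c1CO | intermediate (key-step precursor)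
14 | styrene (two molecules enter 16) | C=Cc1ccccc1 | starting material
15 | bis(ortho-quinone methide) from 13 by loss of two molecules of water (each ring a 6-methylenecyclohexa-2,4-dien-1-one) | C=C1C(OC)=CC(OCc2ccccc2)=C(CC2=C(OC)C(=C)C(=O)C=C2OCc2ccccc2)C1=O | intermediate (not isolated)
16 | (2S)-7-(benzyloxy)-8-{[(2S)-7-(benzyloxy)-5-methoxy-2-phenyl-3,4-dihydro-2H-chromen-6-yl]methyl}-5-methoxy-2-phenyl-3,4-dihydro-2H-chromene | COc1cc(OCc2ccccc2)c(Cc2c(OCc3ccccc3)cc3c(c2OC)CC[C@@H](c2ccccc2)O3)c2c1CC[C@@H](c1ccccc1)O2 | intermediate (key-step product)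
17 | (2S)-8-{[(2S)-7-hydroxy-5-methoxy-2-phenyl-3,4-dihydro-2H-chromen-6-yl]methyl}-5-methoxy-2-phenyl-3,4-dihydro-2H-chromen-7-ol | COc1cc(O)c(Cc2c(O)cc3c(c2OC)CC[C@@H](c2ccccc2)O3)c2c1CC[C@@H](c1ccccc1)O2 | target

Total steps: 9. Longest linear sequence: 8 steps (1 → 2 → 7 → 9 → 11 → 12 → 13 → 16 → 17; the branch from 3 is equally long).

Steps most likely to fail

1. Step 8 (proposed new method). Facial discrimination may be insufficient at one or both sites, and the resulting remote diastereomers would be very hard to separate. The methides may also be consumed by the electron-rich arene positions of a second molecule faster than by styrene. The fallback uses known chemistry, sets out from 12 and comes back at 16. Both formyl groups of 12 would be olefinated with Ph3P=CHC(O)Ph (toluene, 100 °C, Wittig reaction) to give the bis-(E)-enone F1. Both C=C bonds would be saturated with H2 over Pd/C poisoned with Ph2S, which spares benzyl ethers and aryl ketones, to give the diketone F2. Asymmetric transfer hydrogenation with RuCl(p-cymene)[(R,R)-TsDPEN] in HCO2H/Et3N should give the (R,R)-diol F3. Double intramolecular Mitsunobu etherification (PPh3, DIAD, THF, 0 °C) would then close both dihydropyran rings with inversion at each carbinol carbon and deliver (S,S)-16.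

2. Step 5. Ring B may be formylated at the carbon between its two hydroxyls, a third formyl group may be introduced, or the diarylmethane may be cleaved by acid. The fallback sets out from 7 and comes back at 11. Carbinol 7 would be treated with n-BuLi (2.2 equiv, THF, 0 °C), which forms the alkoxide and then lithiates ring B between its two MOM ethers to give the dilithio species F4. Quenching with BrCF2CF2Br should give the bromo carbinol F5. The conditions of step 4 would reduce it to the bromo tetrakis-MOM diarylmethane F6 and then unmask the bromo tetraphenol F7, in which ring B has only the wanted position free. Vilsmeier–Haack formylation as in step 5 would pass through the bromo bis-iminium dichloride F8 to the bromo dialdehyde F9. Hydrodebromination (H2, Pd/C, NaOAc, EtOAc, rt) would return 11.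

3. Step 7. The formyl groups may be over-reduced to methyl groups when borohydride captures quinone methides formed from the phenoxides, and the diol may condense with itself during work-up. The fallback sets out from 12 and comes back at 13. Both hydrogen-bonded phenols of 12 would be allylated (allyl bromide, K2CO3, DMF, 60 °C) to give the bis-allyl ether dialdehyde F10. NaBH4 would reduce the now non-phenolic aldehydes to the bis-allyl ether diol F11. Deallylation with Pd(PPh3)4 and morpholine (THF, rt, Tsuji–Trost) under neutral conditions would then liberate 13.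

Further compounds
F1 | step 8 | (E,E)-bis-enone: 12 with each CHO replaced by CH=CH–C(O)Ph | COc1cc(OCc2ccccc2)c(Cc2c(OCc3ccccc3)cc(O)c(/C=C/C(=O)c3ccccc3)c2OC)c(O)c1/C=C/C(=O)c1ccccc1
F2 | step 8 | diketone: 12 with each CHO replaced by CH2CH2C(O)Ph | COc1cc(OCc2ccccc2)c(Cc2c(OCc3ccccc3)cc(O)c(CCC(=O)c3ccccc3)c2OC)c(O)c1CCC(=O)c1ccccc1
F3 | step 8 | (R,R)-diol: 12 with each CHO replaced by CH2CH2CH(OH)Ph, both carbinol centres R | COc1cc(OCc2ccccc2)c(Cc2c(OCc3ccccc3)cc(O)c(CC[C@@H](O)c3ccccc3)c2OC)c(O)c1CC[C@@H](O)c1ccccc1
F4 | step 5 | lithium alkoxide of 7 lithiated in ring B between the two MOM ethers (dilithio species) | [Li+].[O-]C(c1c(OCOC)cc(OC)cc1OCOC)c1c(OC)cc(OCOC)c([Li])c1OCOC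
F5 | step 5 | [3-bromo-6-methoxy-2,4-bis(methoxymethoxy)phenyl][4-methoxy-2,6-bis(methoxymethoxy)phenyl]methanol | OC(c1c(OCOC)cc(OC)cc1OCOC)c1c(OC)cc(OCOC)c(Br)c1OCOC
F6 | step 5 | bromo tetrakis-MOM diarylmethane (8 with Br between the two MOM ethers of ring B) | COCOc1cc(OC)cc(OCOC)c1Cc1c(OC)cc(OCOC)c(Br)c1OCOC
F7 | step 5 | 2-[(3-bromo-2,4-dihydroxy-6-methoxyphenyl)methyl]-5-methoxybenzene-1,3-diol | COc1cc(O)c(Cc2c(OC)cc(O)c(Br)c2O)c(O)c1
F8 | step 5 | bromo bis(N,N-dimethyliminium) dichloride corresponding to F9 | COc1cc(O)c(Cc2c(O)c(Br)c(O)c(C=[N+](C)C)c2OC)c(O)c1C=[N+](C)C.[Cl-].[Cl-]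
F9 | step 5 | 3-[(5-bromo-3-formyl-4,6-dihydroxy-2-methoxyphenyl)methyl]-2,4-dihydroxy-6-methoxybenzaldehyde | COc1cc(O)c(Cc2c(O)c(Br)c(O)c(C=O)c2OC)c(O)c1C=O
F10 | step 7 | bis-allyl ether of 12 (both free phenols as O-allyl) | COc1cc(OCc2ccccc2)c(Cc2c(OCc3ccccc3)cc(OCC=C)c(C=O)c2OC)c(OCC=C)c1C=O
F11 | step 7 | bis-allyl ether of 13 (both free phenols as O-allyl) | COc1cc(OCc2ccccc2)c(Cc2c(OCc3ccccc3)cc(OCC=C)c(CO)c2OC)c(OCC=C)c1CO
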